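**Plan**

- Retrosynthesis: the C7–O acyl bond is cut first, which removes the 4-hydroxybenzoate. Then O1–C2 and C3–C4 of the tetrahydrofuran are cut together, leaving an enal and a propargylic alcohol.
- Enabling feature: number the ring O1, C2 (aryl), C3 (carrying C7H2O), C4 (=C6H–aryl), C5H2. Then aryl–C2–C3–C7 is the carbon chain of coniferaldehyde (C7 is the formyl carbon) and O1–C5–C4–C6–aryl is a 3-arylprop-2-yn-1-ol, so at ring closure C3 is an enamine carbon and C4 an alkyne carbon.
- Forward: both phenols are silylated and the alkynol is made by Sonogashira coupling. One amine/palladium cascade joins the halves and closes the only new ring, and hydride reduction of the aldehyde ends it. Mitsunobu esterification at C7 and desilylation follow.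
- Stereochemistry: C2 comes from the chiral secondary amine (dynamic kinetic resolution of the reversible oxa-Michael adduct). C3 is set trans to the C2 aryl group in the cyclization transition state. The (E)-alkene comes from anti attack on the metal-bound alkyne followed by protonolysis with retention.

Key step: step 4

Assumption: the diarylprolinol silyl ether shields the iminium β-face in the usual sense (addition on the side remote from the diphenyl(silyloxy)methyl group), so the (R)-catalyst should give the (2R) ether carbon; if induction runs the other way, the (S)-catalyst is used.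

**Step 1**
Reactants: 1 coniferaldehyde, (E)-3-(4-hydroxy-3-methoxyphenyl)prop-2-enal
Product: 2 (E)-3-[4-(tert-butyldimethylsilyloxy)-3-methoxyphenyl]prop-2-enal
Conditions: TBSCl, imidazole, DMF, 0 °C → rt
Reagents that add atoms: tert-butyldimethylsilyl chloride (TBSCl), CC(C)(C)[Si](C)(C)Cl
Why: Phenol O-silylation with a silyl chloride and imidazole is selective for the phenol and leaves the enal untouched, and it masks the acidic OH that would interfere with iminium catalysis and with palladium.

**Step 2**
Reactants: 3 4-bromo-2-methoxyphenol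
Product: 4 (4-bromo-2-methoxyphenoxy)(tert-butyl)dimethylsilane
Conditions: TBSCl, imidazole, DMF, 0 °C → rt
Reagents that add atoms: tert-butyldimethylsilyl chloride (TBSCl), CC(C)(C)[Si](C)(C)Cl
Why: The same phenol O-silylation protects the hydroxyl before cross-coupling, and the aryl silyl ether is stable to amine bases.

**Step 3**
Reactants: 4 (4-bromo-2-methoxyphenoxy)(tert-butyl)dimethylsilane; 5 propargyl alcohol (prop-2-yn-1-ol)
Product: 6 3-[4-(tert-butyldimethylsilyloxy)-3-methoxyphenyl]prop-2-yn-1-ol
Conditions: Pd(PhCN)2Cl2 (3 mol %), [HP(t-Bu)3]BF4 (6 mol %), CuI (2 mol %), i-Pr2NH, dioxane, rt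
Reagents that add atoms: none
Why: Sonogashira coupling, in which the bulky electron-rich phosphine allows oxidative addition of zerovalent palladium into the electron-rich aryl bromide at room temperature while the free propargylic hydroxyl and the aryl silyl ether are tolerated.

**Step 4**
Reactants: 2 (E)-3-[4-(tert-butyldimethylsilyloxy)-3-methoxyphenyl]prop-2-enal; 6 3-[4-(tert-butyldimethylsilyloxy)-3-methoxyphenyl]prop-2-yn-1-ol
Product: 9 [(2R,3S,4E)-2-[4-(tert-butyldimethylsilyloxy)-3-methoxyphenyl]-4-[4-(tert-butyldimethylsilyloxy)-3-methoxybenzylidene]tetrahydrofuran-3-yl]methanol, via oxa-Michael adduct 7 (not isolated), via tetrahydrofuran-3-carbaldehyde 8 (not isolated)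
Conditions: (R)-α,α-diphenylprolinol trimethylsilyl ether (20 mol %), PdCl2(MeCN)2 (5 mol %), PhCO2H (20 mol %), THF, 4 °C → rt; cold short SiO2 pad; then NaBH4, MeOH, −20 °C
Reagents that add atoms: none
Why: Proposed new method: the closest known reaction type is the amine/divalent-palladium co-catalysed oxa-Michael–carbocyclization of enals with terminal propargylic alcohols; it is extended here to an aryl-capped alkyne and intercepted by reduction before the exocyclic alkene can move into conjugation. The (R)-prolinol ether converts 2 into an iminium ion, the hydroxyl of 6 adds reversibly to its β-carbon (O1–C2; adduct 7 and its C2 epimer equilibrate by retro-addition), and the enamine carbon C3 then attacks C4 of the palladium-bound alkyne in a 5-exo-dig closure from the side opposite the metal (C3–C4, the only ring formed), after which protonolysis of the C6–Pd bond with retention and hydrolysis release 8 and both catalysts. C2 is controlled by the catalyst, whose diphenyl(silyloxy)methyl group blocks one β-face and lets only the matched enamine cyclize (dynamic kinetic asymmetric transformation); C3 is controlled by the substrate, the formyl-bearing carbon closing trans to the C2 aryl group in an envelope transition state, which is also the thermodynamically preferred arrangement at this epimerizable position. Anti addition across the alkyne followed by stereoretentive protodepalladation leaves the C6 aryl group cis to C3, which is the (E)-alkene of the target. The step needs 5-exo rather than 6-endo attack, favoured by the three-atom C2–O1–C5 tether although the electron-rich aryl group polarizes the alkyne the other way, and it needs the β,γ-unsaturated aldehyde to survive, which is why metal and amine are removed on a cold silica pad and the filtrate is reduced at once with NaBH4 to the configurationally stable alcohol 9.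

**Step 5**
Reactants: 9 [(2R,3S,4E)-2-[4-(tert-butyldimethylsilyloxy)-3-methoxyphenyl]-4-[4-(tert-butyldimethylsilyloxy)-3-methoxybenzylidene]tetrahydrofuran-3-yl]methanol; 10 4-hydroxybenzoic acid
Product: 11 [(2R,3S,4E)-2-[4-(tert-butyldimethylsilyloxy)-3-methoxyphenyl]-4-[4-(tert-butyldimethylsilyloxy)-3-methoxybenzylidene]tetrahydrofuran-3-yl]methyl 4-hydroxybenzoate
Conditions: PPh3, DIAD, THF, 0 °C → rt
Reagents that add atoms: none
Why: Mitsunobu esterification, in which the carboxylic acid is alkylated by the oxyphosphonium ion of the primary C7 alcohol far faster than the much less acidic phenol (a known chemoselectivity for phenolic acids), and since C7 is a methylene group no stereocentre is touched.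

**Step 6**
Reactants: 11 [(2R,3S,4E)-2-[4-(tert-butyldimethylsilyloxy)-3-methoxyphenyl]-4-[4-(tert-butyldimethylsilyloxy)-3-methoxybenzylidene]tetrahydrofuran-3-yl]methyl 4-hydroxybenzoate
Product: 12 agastenol, [(2R,3S,4E)-2-(4-hydroxy-3-methoxyphenyl)-4-(4-hydroxy-3-methoxybenzylidene)tetrahydrofuran-3-yl]methyl 4-hydroxybenzoate
Conditions: TBAF, AcOH (1:1), THF, 0 °C
Reagents that add atoms: none
Why: Fluoride-mediated cleavage of the two aryl silyl ethers, with AcOH buffering to keep free fluoride and phenoxide low so that the benzoate ester, the benzylic ether at C2 and the alkene geometry should be preserved.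

**Compound list**

1 | coniferaldehyde, (E)-3-(4-hydroxy-3-methoxyphenyl)prop-2-enal | COc1cc(/C=C/C=O)ccc1O | starting material
2 | (E)-3-[4-(tert-butyldimethylsilyloxy)-3-methoxyphenyl]prop-2-enal | COc1cc(/C=C/C=O)ccc1O[Si](C)(C)C(C)(C)C | intermediate
3 | 4-bromo-2-methoxyphenol | COc1cc(Br)ccc1O | starting material
4 | (4-bromo-2-methoxyphenoxy)(tert-butyl)dimethylsilane | COc1cc(Br)ccc1O[Si](C)(C)C(C)(C)C | intermediate
5 | propargyl alcohol (prop-2-yn-1-ol) | C#CCO | starting material
6 | 3-[4-(tert-butyldimethylsilyloxy)-3-methoxyphenyl]prop-2-yn-1-ol | COc1cc(C#CCO)ccc1O[Si](C)(C)C(C)(C)C | intermediate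
7 | (3R)-3-[4-(tert-butyldimethylsilyloxy)-3-methoxyphenyl]-3-({3-[4-(tert-butyldimethylsilyloxy)-3-methoxyphenyl]prop-2-yn-1-yl}oxy)propanal (oxa-Michael adduct, formed reversibly; the epimer that cyclizes is shown) | O=CC[C@@H](OCC#Cc1ccc(O[Si](C)(C)C(C)(C)C)c(OC)c1)c1ccc(O[Si](C)(C)C(C)(C)C)c(OC)c1 | intermediate
8 | (2R,3R,4E)-2-[4-(tert-butyldimethylsilyloxy)-3-methoxyphenyl]-4-[4-(tert-butyldimethylsilyloxy)-3-methoxybenzylidene]tetrahydrofuran-3-carbaldehyde (2,3-trans) | COc1cc(/C=C2/CO[C@@H](c3ccc(O[Si](C)(C)C(C)(C)C)c(OC)c3)[C@@H]2C=O)ccc1O[Si](C)(C)C(C)(C)C | intermediate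
9 | [(2R,3S,4E)-2-[4-(tert-butyldimethylsilyloxy)-3-methoxyphenyl]-4-[4-(tert-butyldimethylsilyloxy)-3-methoxybenzylidene]tetrahydrofuran-3-yl]methanol (2,3-trans) | COc1cc(/C=C2/CO[C@@H](c3ccc(O[Si](C)(C)C(C)(C)C)c(OC)c3)[C@@H]2CO)ccc1O[Si](C)(C)C(C)(C)C | intermediate
10 | 4-hydroxybenzoic acid | O=C(O)c1ccc(O)cc1 | starting material
11 | [(2R,3S,4E)-2-[4-(tert-butyldimethylsilyloxy)-3-methoxyphenyl]-4-[4-(tert-butyldimethylsilyloxy)-3-methoxybenzylidene]tetrahydrofuran-3-yl]methyl 4-hydroxybenzoate | COc1cc(/C=C2/CO[C@@H](c3ccc(O[Si](C)(C)C(C)(C)C)c(OC)c3)[C@@H]2COC(=O)c2ccc(O)cc2)ccc1O[Si](C)(C)C(C)(C)C | intermediate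
12 | agastenol, [(2R,3S,4E)-2-(4-hydroxy-3-methoxyphenyl)-4-(4-hydroxy-3-methoxybenzylidene)tetrahydrofuran-3-yl]methyl 4-hydroxybenzoate | COc1cc(/C=C2/CO[C@@H](c3ccc(O)c(OC)c3)[C@@H]2COC(=O)c2ccc(O)cc2)ccc1O | target

Total step count: 6
Longest linear sequence: 5 steps (steps 2, 3, 4, 5, 6; from 3 to 12)

**Steps most likely to fail**

1. Step 4 (proposed new method). Four processes could defeat it:
- the enamine may not add to the internal alkyne, so the reversible oxa-Michael equilibrium only returns the starting materials;
- attack may occur at the aryl-bearing alkyne carbon (6-endo), because the electron-rich arene polarizes the alkyne that way;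
- addition may be syn instead of anti, giving the wrong alkene geometry;
- the exocyclic double bond may migrate into conjugation with the aldehyde through a dienamine, which erases C3.

The fallback uses known chemistry, sets out from 2 and 6 and rejoins the route at 9. Luche reduction of 2 (NaBH4, CeCl3·7H2O, MeOH, 0 °C) would give (E)-3-[4-(tert-butyldimethylsilyloxy)-3-methoxyphenyl]prop-2-en-1-ol F1. n-BuLi followed by Boc2O (THF, −78 °C → rt) converts it into tert-butyl (E)-3-[4-(tert-butyldimethylsilyloxy)-3-methoxyphenyl]prop-2-en-1-yl carbonate F2. Iridium-catalysed asymmetric allylic etherification of F2 with the copper alkoxide of 6 should then give the branched (R)-1-[4-(tert-butyldimethylsilyloxy)-3-methoxyphenyl]prop-2-en-1-yl 3-[4-(tert-butyldimethylsilyloxy)-3-methoxyphenyl]prop-2-yn-1-yl ether F3, in which O1–C2 is already in place. The alkoxide is made with n-BuLi and CuI, and the catalyst is [Ir(cod)Cl]2 with a BINOL-derived phosphoramidite bearing a bis(1-phenylethyl)amino group, in the antipode that leads to the (R)-ether, in THF. Epoxidation of the terminal alkene (mCPBA, NaHCO3, CH2Cl2) gives 2-{(S)-[4-(tert-butyldimethylsilyloxy)-3-methoxyphenyl]({3-[4-(tert-butyldimethylsilyloxy)-3-methoxyphenyl]prop-2-yn-1-yl}oxy)methyl}oxirane F4. F4 is a mixture at the oxirane carbon, which is of no consequence because that carbon becomes a radical; the ether carbon is unchanged in space and is S only by the priority rules. The trivalent titanium reagent Cp2TiCl (from Cp2TiCl2 and Zn dust, THF, rt) opens the oxirane homolytically to the secondary C3 radical with C7–O–Ti. This radical closes 5-exo-dig onto the aryl alkyne (C3–C4), trans to the C2 aryl group in a chair-like transition state. The linear α-aryl vinyl radical should be quenched from the open C5 side, placing the aryl group cis to C3, and mild acidic work-up gives 9.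

2. Step 5. The activated C7 oxyphosphonium ion could alkylate a phenol oxygen instead of the carboxylate (aryl ether formation), or it could lose a proton from C3 and eliminate towards a conjugated diene.

The fallback acylates instead of displacing at C7; it sets out from 9 and 10 and rejoins the route at 12. Bis-silylation of 10 (TBSCl, imidazole, DMF) gives tert-butyldimethylsilyl 4-(tert-butyldimethylsilyloxy)benzoate F5. Its silyl ester alone is hydrolysed (AcOH, THF, H2O, rt) to 4-(tert-butyldimethylsilyloxy)benzoic acid F6. Steglich acylation of 9 with F6 (EDC·HCl, DMAP, CH2Cl2) leaves the C7–O bond intact and gives [(2R,3S,4E)-2-[4-(tert-butyldimethylsilyloxy)-3-methoxyphenyl]-4-[4-(tert-butyldimethylsilyloxy)-3-methoxybenzylidene]tetrahydrofuran-3-yl]methyl 4-(tert-butyldimethylsilyloxy)benzoate F7. Buffered fluoride as in step 6 removes all three aryl silyl ethers and gives 12.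

3. Step 6. Fluoride or the liberated phenoxides could cleave or transfer the benzoate, and prolonged exposure to base could open the 4-hydroxybenzylic ether at C2 through a quinone methide, which would scramble C2.

The fallback removes the silyl groups before the ester exists; it sets out from 9 and rejoins the route at 12. TBAF/AcOH in THF at 0 °C converts 9 into [(2R,3S,4E)-2-(4-hydroxy-3-methoxyphenyl)-4-(4-hydroxy-3-methoxybenzylidene)tetrahydrofuran-3-yl]methanol F8. Mitsunobu esterification of F8 with 10 (PPh3, DIAD, THF, 0 °C) then gives 12 directly, so that the benzoate never meets fluoride or base. In this step only the carboxylic acid is acidic enough to be alkylated and only the primary alcohol is activated.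

**Further compounds**

F1 | step 4 | (E)-3-[4-(tert-butyldimethylsilyloxy)-3-methoxyphenyl]prop-2-en-1-ol | COc1cc(/C=C/CO)ccc1O[Si](C)(C)C(C)(C)C
F2 | step 4 | tert-butyl (E)-3-[4-(tert-butyldimethylsilyloxy)-3-methoxyphenyl]prop-2-en-1-yl carbonate | COc1cc(/C=C/COC(=O)OC(C)(C)C)ccc1O[Si](C)(C)C(C)(C)C
F3 | step 4 | (R)-1-[4-(tert-butyldimethylsilyloxy)-3-methoxyphenyl]prop-2-en-1-yl 3-[4-(tert-butyldimethylsilyloxy)-3-methoxyphenyl]prop-2-yn-1-yl ether | C=C[C@@H](OCC#Cc1ccc(O[Si](C)(C)C(C)(C)C)c(OC)c1)c1ccc(O[Si](C)(C)C(C)(C)C)c(OC)c1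
F4 | step 4 | 2-{(S)-[4-(tert-butyldimethylsilyloxy)-3-methoxyphenyl]({3-[4-(tert-butyldimethylsilyloxy)-3-methoxyphenyl]prop-2-yn-1-yl}oxy)methyl}oxirane (both epimers at the oxirane carbon) | C1OC1[C@@H](OCC#Cc1ccc(O[Si](C)(C)C(C)(C)C)c(OC)c1)c1ccc(O[Si](C)(C)C(C)(C)C)c(OC)c1
F5 | step 5 | tert-butyldimethylsilyl 4-(tert-butyldimethylsilyloxy)benzoate | CC(C)(C)[Si](C)(C)OC(=O)c1ccc(O[Si](C)(C)C(C)(C)C)cc1
F6 | step 5 | 4-(tert-butyldimethylsilyloxy)benzoic acid | CC(C)(C)[Si](C)(C)Oc1ccc(C(=O)O)cc1
F7 | step 5 | [(2R,3S,4E)-2-[4-(tert-butyldimethylsilyloxy)-3-methoxyphenyl]-4-[4-(tert-butyldimethylsilyloxy)-3-methoxybenzylidene]tetrahydrofuran-3-yl]methyl 4-(tert-butyldimethylsilyloxy)benzoate | COc1cc(/C=C2/CO[C@@H](c3ccc(O[Si](C)(C)C(C)(C)C)c(OC)c3)[C@@H]2COC(=O)c2ccc(O[Si](C)(C)C(C)(C)C)cc2)ccc1O[Si](C)(C)C(C)(C)C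
F8 | step 6 | [(2R,3S,4E)-2-(4-hydroxy-3-methoxyphenyl)-4-(4-hydroxy-3-methoxybenzylidene)tetrahydrofuran-3-yl]methanol | COc1cc(/C=C2/CO[C@@H](c3ccc(O)c(OC)c3)[C@@H]2CO)ccc1O
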